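Everything rests on cutting the C3–C4 bond at the quaternary C4 of ring A, the carbon that carries the equatorial methyl and the axial C19 acetoxymethyl next to C5. Ring A is first made one carbon too large: a trans-fused 6–7 enone whose seven-membered ring holds a trisubstituted β-epoxide (C4–Cx). One Lewis-acid semipinacol shift of C3 from Cx to C4 contracts seven to six, sets C4 stereospecifically and pushes Cx out as the axial C19 aldehyde. The precursor comes in four steps from (R)-carvone, which supplies ring B, C17, C4, C18 and the C5 stereocentre. Its enone later provides C9 and the 7α-hydroxy-8(17)-ene unit.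

Key step: step 5

Remark: labdane numbering is used for all bicyclic compounds. Cx is the extra carbon of the seven-membered ring that becomes C19. α is the face of H-5 and β is the face of the C10 methyl. Compound 2 is carried on as its C6-epimer mixture because step 2 planarises that centre.

Step 1
Reactants: 1 (R)-(−)-carvone
Product: 2 (5R,6S)-6-methylcarvone (major trans epimer, minor 6R epimer also present)
Conditions: LDA, THF, −78 °C; MeI, −78 → 0 °C
Reagents that add atoms: methyl iodide, CI
Why: Kinetic α′-deprotonation of the cross-conjugated enone followed by SN2 methylation (enolate alkylation); the new centre is erased again in step 2, so its configuration does not matter.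

Step 2
Reactants: 2 (5R,6S)-6-methylcarvone; 3 5-iodopent-1-ene
Product: 4 (5S,6S)-2,6-dimethyl-6-(pent-4-en-1-yl)-5-(prop-1-en-2-yl)cyclohex-2-en-1-one (methyl cis, pentenyl trans to the isopropenyl group)
Conditions: LDA, THF, −78 °C; 3, DMPU, −78 °C → rt
Reagents that add atoms: none
Why: Enolate alkylation in which allylic strain with the C6 methyl holds the isopropenyl group pseudoaxial on the planar dienolate, so the iodide should enter anti to it and set the quaternary centre (future C10) with the methyl on the β face.

Step 3
Reactants: 4 dialkylated carvone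
Product: 5 trans-fused 6–7 dienone (C9 ketone, C7=C8 with the C17 methyl, seven-membered ring C10–C1–C2–C3–Cx=C4(CH3)–C5, 5α-H, 10β-CH3)
Conditions: second-generation Grubbs catalyst (5 mol %), CH2Cl2 (high dilution), reflux
Reagents that add atoms: none
Why: Ring-closing metathesis: the catalyst loads on the monosubstituted pentenyl alkene and closes onto the isopropenyl group (both equatorial), the electron-poor trisubstituted enone alkene stays out, and no stereocentre is formed.

Step 4
Reactants: 5 trans-fused 6–7 dienone
Product: 7 4β,xβ-epoxy enone (β-epoxide of 5), via bromohydrin 6 (not isolated)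
Conditions: NBS, DME–H2O, 0 °C; then K2CO3, MeOH, rt
Reagents that add atoms: N-bromosuccinimide, O=C1CCC(=O)N1Br (bromine stays only in 6); water, O
Why: Halohydrin formation and Williamson-type closure: the bromonium ion should form on the open α face and water opens it anti at tertiary C4 from the β face, so carbonate closes the β-epoxide (C4 and Cx set), the face a peracid would not deliver, while the enone alkene is too electron-poor to react.

Step 5
Reactants: 7 4β,xβ-epoxy enone
Product: 8 keto aldehyde (trans-decalin: 9-oxo, C7=C8, 4α-CH3, 4β-CHO = C19, 5α-H, 10β-CH3)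
Conditions: MeAl(OAr)2 (MABR, Ar = 4-bromo-2,6-di-tert-butylphenyl, 2.2 equiv, from Me3Al + 2 ArOH), CH2Cl2, −78 → −40 °C; dilute HCl work-up
Reagents that add atoms: none
Why: The aluminium Lewis acid binds the epoxide oxygen (a second equivalent rests on the enone carbonyl) and heterolyses the weaker tertiary C4–O bond; as charge builds at C4, the C3–Cx σ-bond on the α face opposite the leaving oxygen shifts from Cx to C4 while Cx=O forms, which is the Meinwald/semipinacol rearrangement of a trisubstituted epoxide to an α-quaternary aldehyde for which this bulky reagent is known. Ring A is closed not by a cyclisation mode but by this suprafacial 1,2-alkyl shift, which turns the seven-membered ring C10–C1–C2–C3–Cx–C4–C5 into the six-membered ring C10–C1–C2–C3–C4–C5 and expels Cx as C19. The only new stereocentre, C4, is controlled by the epoxide configuration: C3 enters anti to the β C4–O bond (inversion), so the formyl carbon stays β (axial) and the methyl becomes α (equatorial). The selectivity needed is alkyl shift over the 1,2-hydride shift from Cx (which would lead to a cycloheptanone) and over proton loss. The very bulky aluminium phenoxide favours the rotamer that places only H and O–Al beside the C4 substituents, the flexible seven-membered ring lets the C3–Cx bond align with the empty orbital, and going from seven to six adds driving force. C5 and C10 are untouched and the complexed enone is inert at this temperature.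

Step 6
Reactants: 8 keto aldehyde
Product: 9 19-hydroxy enone
Conditions: NaBH4 (0.5 equiv), CH2Cl2–MeOH, −78 °C
Reagents that add atoms: none
Why: Chemoselective borohydride reduction: at low temperature the aldehyde is reduced much faster than a conjugated ketone flanked by quaternary C10 and the C8 methyl, and no stereocentre is formed.

Step 7
Reactants: 9 19-hydroxy enone
Product: 11 9β,19-diacetoxy-9α-vinyl diene, via bromomagnesium dialkoxide 10 (not isolated)
Conditions: CH2=CHMgBr (4 equiv), CeCl3, THF, −78 → 0 °C; then Ac2O, DMAP, 0 °C → rt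
Reagents that add atoms: vinylmagnesium bromide, C=C[Mg]Br; acetic anhydride, CC(=O)OC(C)=O
Why: Cerium-assisted 1,2-addition of the vinyl Grignard reagent (expected from the α face, anti to the axial C10 methyl) and in-flask O-acylation of both alkoxides; the C19 acetate is the one kept in the target, the tertiary bis-allylic C9 acetate is only a leaving group, and its configuration is erased in step 8.

Step 8
Reactants: 11 9β,19-diacetoxy-9α-vinyl diene
Product: 12 19-acetoxy-13,14,15,16-tetranorlabda-7,11-diene (9α-H, 9β-vinyl)
Conditions: Pd2(dba)3·CHCl3 (2.5 mol %), n-Bu3P (5 mol %), HCO2H, Et3N, THF, rt → 40 °C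
Reagents that add atoms: none
Why: Palladium-catalysed formate hydrogenolysis of an allylic ester (Tsuji–Trost ionisation, then decarboxylative hydride transfer): whichever terminus (C12 or C7) holds palladium in the σ-allyl form, C9 is the γ-carbon that receives hydride, which gives the skipped diene; hydride should arrive on the α face because the adjacent axial C10 methyl blocks the β face (sets 9α-H), and the non-allylic C19 acetate is untouched.

Step 9
Reactants: 12 tetranorlabda-7,11-diene acetate
Product: 13 7α,8α-epoxide of 12
Conditions: mCPBA, CH2Cl2, 0 °C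
Reagents that add atoms: 3-chloroperoxybenzoic acid, O=C(OO)c1cccc(Cl)c1
Why: Prilezhaev epoxidation: the trisubstituted C7=C8 alkene is far more nucleophilic than the vinyl group and should be attacked on the α face, away from the C10 methyl and the β vinyl group, which sets the α C7–O bond and C8.

Step 10
Reactants: 13 7α,8α-epoxide
Product: 14 19-acetoxy-13,14,15,16-tetranorlabda-8(17),11-dien-7α-ol
Conditions: Cp2TiCl2 (2.5 equiv), Mn dust, THF (degassed), rt; aq. NaH2PO4 work-up
Reagents that add atoms: none
Why: Epoxide-to-allylic-alcohol isomerisation by trivalent titanium: Cp2TiCl cleaves C8–O homolytically to the tertiary C8 radical and a second Cp2TiCl removes a hydrogen atom from the exposed C17 methyl to give the exocyclic alkene; the C7–O bond is never broken, so 7α is retained, and acetate and vinyl are inert.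

Step 11
Reactants: 15 but-2-yn-1-ol
Product: 17 (E)-3-iodobut-2-en-1-ol, via alkenylzirconocene 16 (not isolated)
Conditions: Cp2ZrHCl (2.3 equiv), THF, 0 °C → rt; then I2, 0 °C
Reagents that add atoms: Cp2ZrHCl, [H][Zr](Cl)(C1C=CC=C1)C1C=CC=C1 (zirconium stays only in 16); iodine, II
Why: Hydrozirconation–iodinolysis: syn addition of Zr–H places zirconium on the methyl-bearing alkyne carbon, away from the bulky zirconium alkoxide arm, and iodination with retention fixes the E geometry.

Step 12
Reactants: 14 tetranorlabdadienol acetate; 17 (E)-3-iodobut-2-en-1-ol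
Product: 19 19-acetoxylabda-8(17),13E-diene-7α,15-diol (target), via B-alkyl-9-BBN borane 18 (not isolated)
Conditions: 9-BBN-H (2.3 equiv), THF, 0 °C → rt; then 17, PdCl2(dppf) (5 mol %), AsPh3, Cs2CO3, DMF–H2O, rt
Reagents that add atoms: 9-borabicyclo[3.3.1]nonane, [H]B1C2CCCC1CCC2 (boron stays only in 18)
Why: B-alkyl Suzuki–Miyaura coupling: 9-BBN-H first caps the 7-OH as a bulky borinate and should then add to the free vinyl terminus in preference to the exocyclic methylene wedged between the C7 and C9 substituents; coupling keeps the E geometry of 17, aqueous base frees the 7-OH, and no stereocentre is touched.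

Compound list
1 | (R)-(−)-carvone | CC1=CC[C@H](CC1=O)C(C)=C | starting material
2 | (5R,6S)-6-methylcarvone (major epimer) | O=C1C(C)=CC[C@@H](C(C)=C)[C@@H]1C | intermediate
3 | 5-iodopent-1-ene | C=CCCCI | starting material
4 | (5S,6S)-2,6-dimethyl-6-(pent-4-en-1-yl)-5-(prop-1-en-2-yl)cyclohex-2-en-1-one | O=C1C(C)=CC[C@@H](C(C)=C)[C@]1(C)CCCC=C | intermediate
5 | trans-fused 6–7 dienone | O=C1C(C)=CC[C@H]2C(C)=CCCC[C@]12C | intermediate
6 | bromohydrin (4β-OH, xα-Br) | O=C1C(C)=CC[C@H]2[C@@](C)(O)[C@H](Br)CCC[C@]12C | intermediate
7 | 4β,xβ-epoxy enone | O=C1C(C)=CC[C@H]2[C@@]3(C)O[C@H]3CCC[C@]12C | intermediate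
8 | keto aldehyde (4β-CHO, ring A six-membered) | O=C1C(C)=CC[C@H]2[C@@](C)(C=O)CCC[C@]12C | intermediate
9 | 19-hydroxy enone | O=C1C(C)=CC[C@H]2[C@@](C)(CO)CCC[C@]12C | intermediate
10 | bromomagnesium dialkoxide of the 9α-vinyl-9β,19-diol | C=C[C@]1(O[Mg]Br)C(C)=CC[C@H]2[C@@](C)(CO[Mg]Br)CCC[C@]12C | intermediate
11 | 9β,19-diacetoxy-9α-vinyl diene | C=C[C@]1(OC(C)=O)C(C)=CC[C@H]2[C@@](C)(COC(C)=O)CCC[C@]12C | intermediate
12 | 19-acetoxy-13,14,15,16-tetranorlabda-7,11-diene | C=C[C@H]1C(C)=CC[C@H]2[C@@](C)(COC(C)=O)CCC[C@]12C | intermediate
13 | 7α,8α-epoxide of 12 | C=C[C@H]1[C@]3(C)O[C@@H]3C[C@H]2[C@@](C)(COC(C)=O)CCC[C@]12C | intermediate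
14 | 19-acetoxy-13,14,15,16-tetranorlabda-8(17),11-dien-7α-ol | C=C[C@H]1C(=C)[C@H](O)C[C@H]2[C@@](C)(COC(C)=O)CCC[C@]12C | intermediate
15 | but-2-yn-1-ol | CC#CCO | starting material
16 | (E)-alkenylzirconocene chloride, O-zirconated | C/C(=C\CO[Zr](Cl)(C1C=CC=C1)C1C=CC=C1)[Zr](Cl)(C1C=CC=C1)C1C=CC=C1 | intermediate
17 | (E)-3-iodobut-2-en-1-ol | C/C(I)=C\CO | intermediate
18 | C12 B-alkyl-9-BBN borane, 7-O-borinate | C=C1[C@H](OB3C4CCCC3CCC4)C[C@H]2[C@@](C)(COC(C)=O)CCC[C@]2(C)[C@H]1CCB5C6CCCC5CCC6 | intermediate
19 | 19-acetoxylabda-8(17),13E-diene-7α,15-diol | C=C1[C@H](O)C[C@H]2[C@@](C)(COC(C)=O)CCC[C@]2(C)[C@H]1CC/C(C)=C/CO | target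

Total step count: 12. Longest linear sequence: 11 (steps 1–10 and 12).

Steps most likely to fail

Step 5 (key step): the 1,2-hydride shift from Cx or proton loss may outrun the alkyl shift, or a long-lived C4 cation may erode the stereospecificity.
- The fallback keeps the seven-to-six contraction but makes it anionic.
- It sets out from 5. A peracid should epoxidise the open α face to give the α-epoxide F1.
- Ethereal HCl opens F1 at tertiary C4 with inversion to the 4β-chloro-xα-ol F2.
- Dess–Martin periodinane gives the α-chloro ketone F3.
- NaOMe in DME then triggers a Favorskii ring contraction to the 4β-methyl ester F4. The C3 enolate displaces the β chloride with inversion, and methoxide opens the cyclopropanone towards the less substituted C3 carbanion.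
- LiAlH4 reduces ester and enone carbonyl to the 9β,19-diol F5, and MnO2 re-oxidises only the allylic alcohol.
- The fallback comes back to the route at 9.

Step 8: hydride may be delivered to the allyl termini (giving conjugated dienes), β-hydride elimination of the allylpalladium species may compete, or the crowded tertiary acetate may form incompletely in step 7.
- The fallback sets C9 by hydroboration instead. It sets out from 9.
- Ac2O/pyridine gives the 19-acetoxy enone F6.
- CH2Br2/Zn/TiCl4 (Lombardo methylenation, which spares esters) gives the 7,9(11)-diene F7.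
- 9-BBN-H adds to the exocyclic methylene from the α face, and NaBO3 oxidation gives the 11-alcohol F8 (9α-H).
- Dess–Martin periodinane gives the 11-aldehyde F9.
- Wittig methylenation (Ph3P=CH2, −78 °C) comes back to the route at 12.

Step 12: 9-BBN-H may not discriminate well enough between the vinyl group and the exocyclic methylene.
- The fallback changes the order so that no second reactive alkene is present during hydroboration. It sets out from 13.
- 9-BBN-H gives the epoxy B-alkyl borane F10.
- Suzuki–Miyaura coupling with 17 under the same catalyst gives 19-acetoxy-7α,8α-epoxylabd-13E-en-15-ol F11.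
- The epoxide is then isomerised by a base-type syn-elimination through a C17 hydrogen with Et2Al(tmp) (tmp = 2,2,6,6-tetramethylpiperidide) in benzene at 0 °C.
- Trivalent titanium is avoided here because a C8 radical would add to the side-chain alkene.
- The fallback comes back to the route at 19.

Further compounds
F1 | step 5 | 4α,xα-epoxy enone | O=C1C(C)=CC[C@H]2[C@]3(C)O[C@@H]3CCC[C@]12C
F2 | step 5 | 4β-chloro-xα-hydroxy enone | O=C1C(C)=CC[C@H]2[C@@](C)(Cl)[C@H](O)CCC[C@]12C
F3 | step 5 | 4β-chloro-x-oxo enone | O=C1C(C)=CC[C@H]2[C@@](C)(Cl)C(=O)CCC[C@]12C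
F4 | step 5 | 4β-methoxycarbonyl enone (ring A six-membered) | O=C1C(C)=CC[C@H]2[C@@](C)(C(=O)OC)CCC[C@]12C
F5 | step 5 | 9β,19-diol | O[C@H]1C(C)=CC[C@H]2[C@@](C)(CO)CCC[C@]12C
F6 | step 8 | 19-acetoxy enone | O=C1C(C)=CC[C@H]2[C@@](C)(COC(C)=O)CCC[C@]12C
F7 | step 8 | 19-acetoxy-7,9(11)-diene | C=C1C(C)=CC[C@H]2[C@@](C)(COC(C)=O)CCC[C@]12C
F8 | step 8 | 19-acetoxy-11-hydroxy-7-ene (9α-H) | OC[C@H]1C(C)=CC[C@H]2[C@@](C)(COC(C)=O)CCC[C@]12C
F9 | step 8 | 19-acetoxy-7-en-11-al (9α-H) | O=C[C@H]1C(C)=CC[C@H]2[C@@](C)(COC(C)=O)CCC[C@]12C
F10 | step 12 | epoxy B-alkyl-9-BBN borane | C(C[C@H]1[C@]3(C)O[C@@H]3C[C@H]2[C@@](C)(COC(C)=O)CCC[C@]12C)B4C5CCCC4CCC5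
F11 | step 12 | 19-acetoxy-7α,8α-epoxylabd-13E-en-15-ol | OC/C=C(C)/CC[C@H]1[C@]3(C)O[C@@H]3C[C@H]2[C@@](C)(COC(C)=O)CCC[C@]12C
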